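**Retrosynthetic overview**

- Ring atoms of the ten-membered ring are numbered C1–C10 (C1=C2 cis olefin, C4 bears CO2Me, C5 bears the acetoxymethylidene carbon, C8 is CH(Me), C9 is quaternary). The trienol acetate comes from O-acetylation of a C5-formyl enoate, which comes from the C5 enol triflate of a ten-membered β-keto ester whose C1=C2 olefin is a reduced alkyne.
- Feature used: C1 and C5 are 1,5-related across the ten-membered ring. A C1–C5 bond turns it into a cyclopentane (C1–C5) fused to a cycloheptane (C1, C5–C10). A C2 ketone with a C1–C5 epoxide in that bicycle fragments back to C1≡C2 and a C5 ketone next to the C4 ester.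
- The epoxy ketone comes from hydroxyl-directed epoxidation and oxidation of a cyclopentenol, closed at C1–C2 by a Nozaki–Hiyama–Kishi reaction. Its precursor arises by conjugate addition and enolate triflation on a C5-alkylidene keto ester of the C1 ketone.
- The C1 ketone comes from 1,2-carbonyl transposition of a C10 ketone, made by copper-catalysed asymmetric AlMe3 addition to 2-methylcycloheptenone with enolate alkylation (sets C8, then C9).
- Ring order: seven-membered ring (purchased), five-membered ring (step 10), ten-membered ring (step 13, by cutting the shared bond).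

Key step: step 13

Remark: C2, C4 and the epoxide face of the bicyclic intermediates are carried as diastereomer mixtures, because these centres become sp2 or enolisable in steps 12 and 13; only C8 and C9 are controlled.

**Route**

Step 1
Reactants: 1 2-(furan-3-yl)ethan-1-ol
Product: 2 2-(furan-3-yl)ethyl trifluoromethanesulfonate
Conditions: Tf2O, 2,6-lutidine, CH2Cl2, −78 °C; used cold without chromatography
Reagents that add atoms: trifluoromethanesulfonic anhydride, O=S(=O)(OS(=O)(=O)C(F)(F)F)C(F)(F)F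
Why: O-sulfonylation of a primary alcohol is much faster than attack on the furan at −78 °C, and the triflate is a far better SN2 partner than a halide for the hindered enolate of step 2 (alcohol triflation).

Step 2
Reactants: 3 2-methylcyclohept-2-en-1-one; 2 2-(furan-3-yl)ethyl trifluoromethanesulfonate
Product: 6 (2S,3R)-2-[2-(furan-3-yl)ethyl]-2,3-dimethylcycloheptan-1-one, via aluminium enolate 4 (not isolated), via lithium enolate 5 (not isolated)
Conditions: AlMe3, Cu(O2CC4H3S) (5 mol%), one enantiomer of the binaphthol-derived N,N-bis(1-phenylethyl)phosphoramidite (10 mol%), Et2O, −30 °C; MeLi, THF, −78 → 0 °C; then 2, DMPU, −78 → −20 °C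
Reagents that add atoms: trimethylaluminium, C[Al](C)C
Why: Copper-catalysed asymmetric conjugate addition of AlMe3 to an α-substituted cycloalkenone followed by alkylation of the regiodefined tetrasubstituted enolate (tandem conjugate addition–enolate alkylation); the ligand antipode that gives 3R sets C8, and the triflate should enter anti to the new C8 methyl, which puts the two methyls cis and sets C9.

Step 3
Reactants: 6 (2S,3R)-2-[2-(furan-3-yl)ethyl]-2,3-dimethylcycloheptan-1-one
Product: 8 (6R,7S)-7-[2-(furan-3-yl)ethyl]-6,7-dimethylcyclohept-1-en-1-yl trifluoromethanesulfonate, via potassium enolate 7 (not isolated)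
Conditions: KN(SiMe3)2, THF, −78 °C; PhNTf2, −78 → 0 °C
Reagents that add atoms: N-phenylbis(trifluoromethanesulfonimide), O=S(=O)(N(c1ccccc1)S(=O)(=O)C(F)(F)F)C(F)(F)F
Why: The ketone has α-hydrogens on one side only (the other α-carbon is quaternary), so enolate O-triflation can give a single enol triflate (enol triflate formation).

Step 4
Reactants: 8 (6R,7S)-7-[2-(furan-3-yl)ethyl]-6,7-dimethylcyclohept-1-en-1-yl trifluoromethanesulfonate
Product: 9 3-{2-[(1S,7R)-1,7-dimethylcyclohept-2-en-1-yl]ethyl}furan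
Conditions: Pd(OAc)2 (5 mol%), PPh3, Bu3N, HCO2H, DMF, 60 °C
Reagents that add atoms: none
Why: Palladium-catalysed formate hydrogenolysis of an enol triflate replaces OTf by H under conditions the furan tolerates, and the olefin cannot migrate toward the quaternary carbon.

Step 5
Reactants: 9 3-{2-[(1S,7R)-1,7-dimethylcyclohept-2-en-1-yl]ethyl}furan
Product: 11 (3R,4R)-3-[2-(furan-3-yl)ethyl]-3,4-dimethylcycloheptan-1-ol, via alkylborane 10 (not isolated)
Conditions: 9-BBN, THF, 0 → 65 °C; then NaOH, H2O2, 0 → 25 °C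
Reagents that add atoms: hydrogen peroxide, OO
Why: Hydroboration–oxidation; the bulky borane should add boron to the olefin carbon remote from the quaternary centre, so the oxygen ends on C1, and the carbinol configuration is irrelevant.

Step 6
Reactants: 11 (3R,4R)-3-[2-(furan-3-yl)ethyl]-3,4-dimethylcycloheptan-1-ol
Product: 12 (3R,4R)-3-[2-(furan-3-yl)ethyl]-3,4-dimethylcycloheptan-1-one
Conditions: Dess–Martin periodinane, NaHCO3, CH2Cl2, 25 °C
Reagents that add atoms: none
Why: Dess–Martin oxidation of the secondary alcohol completes the 1,2-carbonyl transposition under neutral conditions that leave the furan alone.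

Step 7
Reactants: 12 (3R,4R)-3-[2-(furan-3-yl)ethyl]-3,4-dimethylcycloheptan-1-one; 13 methyl 2-oxoacetate
Product: 17 methyl (2E)-2-[(4R,5R)-4-[2-(furan-3-yl)ethyl]-4,5-dimethyl-2-oxocycloheptylidene]acetate, via lithium enolate 14 (not isolated), via lithium aldolate 15 (not isolated), via mesylate 16 (not isolated)
Conditions: LiN(iPr)2, THF, −78 °C; 13, −78 °C; MsCl, −78 → 0 °C; DBU, 0 → 25 °C
Reagents that add atoms: none
Why: Kinetic deprotonation should occur at the α-CH2 not flanked by the quaternary carbon (C5), aldol addition to the non-enolisable glyoxylate and E1cB loss of mesylate then give the conjugated (E)-alkylidene (directed aldol condensation).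

Step 8
Reactants: 17 methyl (2E)-2-[(4R,5R)-4-[2-(furan-3-yl)ethyl]-4,5-dimethyl-2-oxocycloheptylidene]acetate; 18 (1,3-dioxolan-2-ylmethyl)magnesium bromide
Product: 20 methyl 3-(1,3-dioxolan-2-yl)-2-[(4R,5R)-4-[2-(furan-3-yl)ethyl]-4,5-dimethyl-2-(trifluoromethanesulfonyloxy)cyclohept-1-en-1-yl]propanoate, via magnesium enolate 19 (not isolated)
Conditions: 18, CuBr·SMe2 (10 mol%), THF, −78 → −40 °C; then N-(5-chloropyridin-2-yl)bis(trifluoromethanesulfonimide), −78 → 0 °C
Reagents that add atoms: N-(5-chloropyridin-2-yl)bis(trifluoromethanesulfonimide), O=S(=O)(N(c1ccc(Cl)cn1)S(=O)(=O)C(F)(F)F)C(F)(F)F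
Why: Copper-catalysed 1,4-addition should occur at the exocyclic carbon, which is β to the ketone and the less hindered terminus, and O-triflation of the resulting tetrasubstituted enolate fixes the C1=C5 double bond (conjugate addition–enolate trapping); C4 forms as a mixture that is erased later.

Step 9
Reactants: 20 methyl 3-(1,3-dioxolan-2-yl)-2-[(4R,5R)-4-[2-(furan-3-yl)ethyl]-4,5-dimethyl-2-(trifluoromethanesulfonyloxy)cyclohept-1-en-1-yl]propanoate
Product: 21 methyl 2-[(4R,5R)-4-[2-(furan-3-yl)ethyl]-4,5-dimethyl-2-(trifluoromethanesulfonyloxy)cyclohept-1-en-1-yl]-4-oxobutanoate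
Conditions: 2 M aq. HCl, THF, 25 °C
Reagents that add atoms: water, O
Why: Acid-catalysed acetal hydrolysis unmasks the aldehyde; the vinyl triflate, methyl ester and 3-alkylfuran should survive dilute acid at room temperature.

Step 10
Reactants: 21 methyl 2-[(4R,5R)-4-[2-(furan-3-yl)ethyl]-4,5-dimethyl-2-(trifluoromethanesulfonyloxy)cyclohept-1-en-1-yl]-4-oxobutanoate
Product: 23 methyl (5R,6R)-5-[2-(furan-3-yl)ethyl]-3-hydroxy-5,6-dimethyl-1,2,3,4,5,6,7,8-octahydroazulene-1-carboxylate, via alkenylchromium dichloride 22 (not isolated)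
Conditions: CrCl2 (6 equiv), NiCl2 (5 mol%), DMF, 25 °C
Reagents that add atoms: none
Why: Nozaki–Hiyama–Kishi reaction; zerovalent nickel inserts into the vinyl triflate, the alkenylchromium adds to the tethered aldehyde to close the five-membered ring at C1–C2, and the ester and furan are not touched.

Step 11
Reactants: 23 methyl (5R,6R)-5-[2-(furan-3-yl)ethyl]-3-hydroxy-5,6-dimethyl-1,2,3,4,5,6,7,8-octahydroazulene-1-carboxylate
Product: 24 methyl (5R,6R)-3a,8a-epoxy-5-[2-(furan-3-yl)ethyl]-3-hydroxy-5,6-dimethyldecahydroazulene-1-carboxylate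
Conditions: VO(acac)2 (5 mol%), tBuOOH (decane), CH2Cl2, 0 °C
Reagents that add atoms: tert-butyl hydroperoxide, CC(C)(C)OO
Why: Vanadium-catalysed hydroxyl-directed epoxidation oxidises only the allylic-alcohol olefin, syn to OH, and should spare the electron-rich furan that a dioxirane or peracid would attack.

Step 12
Reactants: 24 methyl (5R,6R)-3a,8a-epoxy-5-[2-(furan-3-yl)ethyl]-3-hydroxy-5,6-dimethyldecahydroazulene-1-carboxylate
Product: 25 methyl (5R,6R)-3a,8a-epoxy-5-[2-(furan-3-yl)ethyl]-5,6-dimethyl-3-oxodecahydroazulene-1-carboxylate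
Conditions: Dess–Martin periodinane, NaHCO3, CH2Cl2, 0 → 25 °C
Reagents that add atoms: none
Why: Dess–Martin oxidation gives the α,β-epoxy ketone without base, so β-elimination of the epoxide through the acidic C4–H is avoided.

Step 13
Reactants: 25 methyl (5R,6R)-3a,8a-epoxy-5-[2-(furan-3-yl)ethyl]-5,6-dimethyl-3-oxodecahydroazulene-1-carboxylate
Product: 27 methyl (6R,7R)-6-[2-(furan-3-yl)ethyl]-6,7-dimethyl-10-oxocyclodec-3-yne-1-carboxylate, via tosylhydrazone 26 (not isolated)
Conditions: TsNHNH2 (1.1 equiv), CH2Cl2/AcOH (2:1), −20 → 25 °C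
Reagents that add atoms: none
Why: The only ketone (C2) condenses with TsNHNH2; the hydrazone nitrogen then pushes electrons through C2=N into C1 and opens the C1–O bond to an azoalkene with the oxygen left on C5, and collapse of that oxygen to the C5 carbonyl breaks the C1–C5 bond while C1≡C2 forms and N2 and p-toluenesulfinate leave. The closest known reaction is the Eschenmoser–Tanabe fragmentation of ring-fused α,β-epoxy ketones to cycloalkynones. The ten-membered ring is not closed by a cyclisation: it appears when the bond shared by the five- and seven-membered rings is cut, so no medium-ring bond formation is needed. No stereocentre is created; C1, C5 and (through the enolisable β-keto ester) C4 lose theirs, which is why their configuration in 25 does not matter, and C8 and C9 are untouched. The selectivity needed is fragmentation over simple epoxide opening or acid-induced epoxide rearrangement; the rigid fused bicycle holds the C1–C5 σ bond aligned with the azoalkene π system and irreversible loss of N2 drives the cleavage, while mild acid at low temperature should spare the furan and ester.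

Step 14
Reactants: 27 methyl (6R,7R)-6-[2-(furan-3-yl)ethyl]-6,7-dimethyl-10-oxocyclodec-3-yne-1-carboxylate
Product: 28 methyl (3Z,6R,7R)-6-[2-(furan-3-yl)ethyl]-6,7-dimethyl-10-oxocyclodec-3-ene-1-carboxylate
Conditions: H2 (1 atm), Pd/CaCO3/Pb(OAc)2, quinoline, EtOAc, 25 °C
Reagents that add atoms: none
Why: Lindlar-type semihydrogenation delivers H2 syn on the poisoned palladium surface and should stop at the cis olefin, leaving furan and β-keto ester intact.

Step 15
Reactants: 28 methyl (3Z,6R,7R)-6-[2-(furan-3-yl)ethyl]-6,7-dimethyl-10-oxocyclodec-3-ene-1-carboxylate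
Product: 30 methyl (1(10)Z,3Z,6R,7R)-6-[2-(furan-3-yl)ethyl]-6,7-dimethyl-10-(trifluoromethanesulfonyloxy)cyclodeca-1(10),3-diene-1-carboxylate, via sodium enolate 29 (not isolated)
Conditions: NaH, THF, 0 °C; PhNTf2, 0 → 25 °C
Reagents that add atoms: N-phenylbis(trifluoromethanesulfonimide), O=S(=O)(N(c1ccccc1)S(=O)(=O)C(F)(F)F)C(F)(F)F
Why: The sodium enolate of the β-keto ester is chelated and is O-triflated with OTf cis to the ester (enol triflate formation).

Step 16
Reactants: 30 methyl (1(10)Z,3Z,6R,7R)-6-[2-(furan-3-yl)ethyl]-6,7-dimethyl-10-(trifluoromethanesulfonyloxy)cyclodeca-1(10),3-diene-1-carboxylate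
Product: 31 methyl (1(10)Z,3Z,6R,7R)-10-formyl-6-[2-(furan-3-yl)ethyl]-6,7-dimethylcyclodeca-1(10),3-diene-1-carboxylate
Conditions: Pd(PPh3)4 (5 mol%), CO (1 atm), Bu3SnH (slow addition), THF, 50 °C
Reagents that add atoms: carbon monoxide, [C-]#[O+]
Why: Palladium-catalysed reductive carbonylation (formylation) of the electron-poor vinyl triflate with CO and Bu3SnH proceeds with retention of olefin geometry.

Step 17
Reactants: 31 methyl (1(10)Z,3Z,6R,7R)-10-formyl-6-[2-(furan-3-yl)ethyl]-6,7-dimethylcyclodeca-1(10),3-diene-1-carboxylate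
Product: 33 methyl (1E,3Z,6R,7R,10Z)-10-[(acetyloxy)methylidene]-6-[2-(furan-3-yl)ethyl]-6,7-dimethylcyclodeca-1,3-diene-1-carboxylate, via magnesium trienolate 32 (not isolated)
Conditions: MgBr2·OEt2, Et3N, Ac2O, CH2Cl2, 0 °C
Reagents that add atoms: acetic anhydride, CC(=O)OC(C)=O
Why: Soft enolisation: magnesium chelates the aldehyde and ester oxygens, Et3N removes the doubly allylic γ-hydrogen at C3 and the trienolate is O-acetylated (dienol acetate formation); the chelate holds the enol oxygen cis to C4, which should give the (Z)-acetoxymethylidene, and the ring keeps both ring olefins cis.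

**Compound list**

1 | 2-(furan-3-yl)ethan-1-ol | OCCc1ccoc1 | starting material
2 | 2-(furan-3-yl)ethyl trifluoromethanesulfonate | FC(F)(F)S(=O)(=O)OCCc1ccoc1 | intermediate
3 | 2-methylcyclohept-2-en-1-one | CC1=CCCCCC1=O | starting material
4 | dimethylaluminium (3R)-2,3-dimethylcyclohept-1-en-1-olate (not isolated) | C1CC[C@@H](C)C(C)=C(O[Al](C)C)C1 | intermediate
5 | lithium (3R)-2,3-dimethylcyclohept-1-en-1-olate (not isolated) | C1CC[C@@H](C)C(C)=C(O[Li])C1 | intermediate
6 | (2S,3R)-2-[2-(furan-3-yl)ethyl]-2,3-dimethylcycloheptan-1-one | C1CC[C@@H](C)[C@](C)(CCc2ccoc2)C(=O)C1 | intermediate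
7 | potassium (6R,7S)-7-[2-(furan-3-yl)ethyl]-6,7-dimethylcyclohept-1-en-1-olate (not isolated) | C1CC[C@@H](C)[C@](C)(CCc2ccoc2)C(O[K])=C1 | intermediate
8 | (6R,7S)-7-[2-(furan-3-yl)ethyl]-6,7-dimethylcyclohept-1-en-1-yl trifluoromethanesulfonate | C1CC[C@@H](C)[C@](C)(CCc2ccoc2)C(OS(=O)(=O)C(F)(F)F)=C1 | intermediate
9 | 3-{2-[(1S,7R)-1,7-dimethylcyclohept-2-en-1-yl]ethyl}furan | C1CC[C@@H](C)[C@](C)(CCc2ccoc2)C=C1 | intermediate
10 | 9-{(3R,4R)-3-[2-(furan-3-yl)ethyl]-3,4-dimethylcycloheptyl}-9-borabicyclo[3.3.1]nonane (C1 epimers, not isolated) | C1(B2C3CCCC2CCC3)CCC[C@@H](C)[C@](C)(CCc4ccoc4)C1 | intermediate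
11 | (3R,4R)-3-[2-(furan-3-yl)ethyl]-3,4-dimethylcycloheptan-1-ol (C1 epimers) | OC1CCC[C@@H](C)[C@](C)(CCc2ccoc2)C1 | intermediate
12 | (3R,4R)-3-[2-(furan-3-yl)ethyl]-3,4-dimethylcycloheptan-1-one | O=C1CCC[C@@H](C)[C@](C)(CCc2ccoc2)C1 | intermediate
13 | methyl 2-oxoacetate (methyl glyoxylate) | COC(=O)C=O | starting material
14 | lithium (5R,6R)-6-[2-(furan-3-yl)ethyl]-5,6-dimethylcyclohept-1-en-1-olate (not isolated) | [Li]OC1=CCC[C@@H](C)[C@](C)(CCc2ccoc2)C1 | intermediate
15 | lithium alkoxide of methyl 2-[(4R,5R)-4-[2-(furan-3-yl)ethyl]-4,5-dimethyl-2-oxocycloheptyl]-2-hydroxyacetate (diastereomers, not isolated) | COC(=O)C(O[Li])C1CC[C@@H](C)[C@](C)(CCc2ccoc2)CC1=O | intermediate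
16 | methyl 2-[(4R,5R)-4-[2-(furan-3-yl)ethyl]-4,5-dimethyl-2-oxocycloheptyl]-2-(methanesulfonyloxy)acetate (diastereomers, not isolated) | COC(=O)C(OS(C)(=O)=O)C1CC[C@@H](C)[C@](C)(CCc2ccoc2)CC1=O | intermediate
17 | methyl (2E)-2-[(4R,5R)-4-[2-(furan-3-yl)ethyl]-4,5-dimethyl-2-oxocycloheptylidene]acetate | COC(=O)/C=C1\CC[C@@H](C)[C@](C)(CCc2ccoc2)CC1=O | intermediate
18 | (1,3-dioxolan-2-ylmethyl)magnesium bromide | Br[Mg]CC1OCCO1 | starting material
19 | bromomagnesium enolate from 1,4-addition of 18 to 17 (O–MgBr on C1, C1=C5 enolate, C4 epimers, not isolated) | COC(=O)C(CC1OCCO1)C2=C(O[Mg]Br)C[C@@](C)(CCc3ccoc3)[C@H](C)CC2 | intermediate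
20 | methyl 3-(1,3-dioxolan-2-yl)-2-[(4R,5R)-4-[2-(furan-3-yl)ethyl]-4,5-dimethyl-2-(trifluoromethanesulfonyloxy)cyclohept-1-en-1-yl]propanoate (C2 epimers of the propanoate) | COC(=O)C(CC1OCCO1)C2=C(OS(=O)(=O)C(F)(F)F)C[C@@](C)(CCc3ccoc3)[C@H](C)CC2 | intermediate
21 | methyl 2-[(4R,5R)-4-[2-(furan-3-yl)ethyl]-4,5-dimethyl-2-(trifluoromethanesulfonyloxy)cyclohept-1-en-1-yl]-4-oxobutanoate (C2 epimers) | COC(=O)C(CC=O)C1=C(OS(=O)(=O)C(F)(F)F)C[C@@](C)(CCc2ccoc2)[C@H](C)CC1 | intermediate
22 | alkenylchromium dichloride derived from 21 (CrCl2 in place of OTf, trivalent chromium, not isolated) | COC(=O)C(CC=O)C1=C([Cr](Cl)Cl)C[C@@](C)(CCc2ccoc2)[C@H](C)CC1 | intermediate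
23 | methyl (5R,6R)-5-[2-(furan-3-yl)ethyl]-3-hydroxy-5,6-dimethyl-1,2,3,4,5,6,7,8-octahydroazulene-1-carboxylate (C1/C3 diastereomers) | OC1CC(C(=O)OC)C2=C1C[C@@](C)(CCc3ccoc3)[C@H](C)CC2 | intermediate
24 | methyl (5R,6R)-3a,8a-epoxy-5-[2-(furan-3-yl)ethyl]-3-hydroxy-5,6-dimethyldecahydroazulene-1-carboxylate (diastereomers at C1, C3 and epoxide face) | OC1CC(C(=O)OC)C2(O3)CC[C@@H](C)[C@](C)(CCc4ccoc4)CC123 | intermediate
25 | methyl (5R,6R)-3a,8a-epoxy-5-[2-(furan-3-yl)ethyl]-5,6-dimethyl-3-oxodecahydroazulene-1-carboxylate (diastereomers at C1 and epoxide face; key-step precursor) | O=C1CC(C(=O)OC)C2(O3)CC[C@@H](C)[C@](C)(CCc4ccoc4)CC123 | intermediate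
26 | 4-methylbenzenesulfonylhydrazone of 25 at the ring ketone (not isolated) | Cc1ccc(cc1)S(=O)(=O)NN=C1CC(C(=O)OC)C2(O3)CC[C@@H](C)[C@](C)(CCc4ccoc4)CC123 | intermediate
27 | methyl (6R,7R)-6-[2-(furan-3-yl)ethyl]-6,7-dimethyl-10-oxocyclodec-3-yne-1-carboxylate (keto form drawn, C1 enolisable) | COC(=O)C1CC#CC[C@@](C)(CCc2ccoc2)[C@H](C)CCC1=O | intermediate
28 | methyl (3Z,6R,7R)-6-[2-(furan-3-yl)ethyl]-6,7-dimethyl-10-oxocyclodec-3-ene-1-carboxylate | COC(=O)C1C/C=C\C[C@@](C)(CCc2ccoc2)[C@H](C)CCC1=O | intermediate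
29 | sodium (Z)-enolate of 28 (ONa on the former ketone carbon, cis to CO2Me, not isolated) | COC(=O)/C1=C(\O[Na])CC[C@@H](C)[C@](C)(CCc2ccoc2)C/C=C\C1 | intermediate
30 | methyl (1(10)Z,3Z,6R,7R)-6-[2-(furan-3-yl)ethyl]-6,7-dimethyl-10-(trifluoromethanesulfonyloxy)cyclodeca-1(10),3-diene-1-carboxylate | COC(=O)/C1=C(\OS(=O)(=O)C(F)(F)F)CC[C@@H](C)[C@](C)(CCc2ccoc2)C/C=C\C1 | intermediate
31 | methyl (1(10)Z,3Z,6R,7R)-10-formyl-6-[2-(furan-3-yl)ethyl]-6,7-dimethylcyclodeca-1(10),3-diene-1-carboxylate | COC(=O)/C1=C(\C=O)CC[C@@H](C)[C@](C)(CCc2ccoc2)C/C=C\C1 | intermediate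
32 | bromomagnesium trienolate of 31 (OMgBr on the exocyclic carbon, cis to C4, not isolated) | COC(=O)/C1=C/C=C\C[C@@](C)(CCc2ccoc2)[C@H](C)CC\C1=C\O[Mg]Br | intermediate
33 | methyl (1E,3Z,6R,7R,10Z)-10-[(acetyloxy)methylidene]-6-[2-(furan-3-yl)ethyl]-6,7-dimethylcyclodeca-1,3-diene-1-carboxylate | COC(=O)/C1=C/C=C\C[C@@](C)(CCc2ccoc2)[C@H](C)CC\C1=C\OC(C)=O | target

**Step count and risks**

Total step count: 17. Longest linear sequence: 17 (from 1; 16 from 3).

Steps most likely to fail:

1. Step 2. The hindered, basic enolate may eliminate the β-furylethyl triflate or exchange protons before it alkylates, and facial selectivity of the alkylation on a seven-membered ring may be modest. Fallback, from 3 to 6: the same copper-catalysed AlMe3 addition and MeLi activation are run, but the enolate is quenched with allyl iodide, which cannot eliminate, to give (2S,3R)-2,3-dimethyl-2-(prop-2-en-1-yl)cycloheptan-1-one F1. OsO4 (cat.)/NaIO4 cleaves the terminal olefin to 2-[(1S,2R)-1,2-dimethyl-7-oxocycloheptyl]acetaldehyde F2. 3-Furyllithium (3-bromofuran, BuLi, −78 °C) adds to the aldehyde only, giving (2S,3R)-2-[2-(furan-3-yl)-2-hydroxyethyl]-2,3-dimethylcycloheptan-1-one F3. Barton–McCombie deoxygenation through the O-phenyl thionocarbonate F4 (PhOC(S)Cl, pyridine; then Bu3SnH, AIBN) comes back to 6.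

2. Step 13. Hydrazone formation at the hindered ketone may be slower than acid-induced epoxide opening, or the opened azoalkene may collapse by paths other than C1–C5 scission. Fallback, from 25 to 28: SmI2 (THF/MeOH, −78 °C) cleaves the C1–O bond to methyl (5R,6R)-5-[2-(furan-3-yl)ethyl]-8a-hydroxy-5,6-dimethyl-3-oxodecahydroazulene-1-carboxylate F5. NaBH4 gives methyl (5R,6R)-5-[2-(furan-3-yl)ethyl]-3,8a-dihydroxy-5,6-dimethyldecahydroazulene-1-carboxylate F6. Only the secondary hydroxyl is mesylated, to methyl (5R,6R)-5-[2-(furan-3-yl)ethyl]-8a-hydroxy-3-(methanesulfonyloxy)-5,6-dimethyldecahydroazulene-1-carboxylate F7. KOtBu then triggers a Grob fragmentation of the same C1–C5 bond and gives the cis-cyclodecenone 28 directly. This needs the C2–O bond anti to the fusion bond and cis to C10 (H on C1 and the mesylate trans); a Mitsunobu inversion would correct the other C2 epimer.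

3. Step 17. Acetylation may occur on carbon, enolisation may go toward C6, or the enol geometry may erode during work-up of the sensitive trienyl acetate.

**Further compounds**

F1 | step 2 | (2S,3R)-2,3-dimethyl-2-(prop-2-en-1-yl)cycloheptan-1-one | C1CC[C@@H](C)[C@](C)(CC=C)C(=O)C1
F2 | step 2 | 2-[(1S,2R)-1,2-dimethyl-7-oxocycloheptyl]acetaldehyde | C1CC[C@@H](C)[C@](C)(CC=O)C(=O)C1
F3 | step 2 | (2S,3R)-2-[2-(furan-3-yl)-2-hydroxyethyl]-2,3-dimethylcycloheptan-1-one (carbinol epimers) | C1CC[C@@H](C)[C@](C)(CC(O)c2ccoc2)C(=O)C1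
F4 | step 2 | O-{2-[(1S,2R)-1,2-dimethyl-7-oxocycloheptyl]-1-(furan-3-yl)ethyl} O-phenyl carbonothioate | C1CC[C@@H](C)[C@](C)(CC(OC(=S)Oc2ccccc2)c3ccoc3)C(=O)C1
F5 | step 13 | methyl (5R,6R)-5-[2-(furan-3-yl)ethyl]-8a-hydroxy-5,6-dimethyl-3-oxodecahydroazulene-1-carboxylate | O=C1CC(C(=O)OC)C2(O)CC[C@@H](C)[C@](C)(CCc3ccoc3)CC12
F6 | step 13 | methyl (5R,6R)-5-[2-(furan-3-yl)ethyl]-3,8a-dihydroxy-5,6-dimethyldecahydroazulene-1-carboxylate | OC1CC(C(=O)OC)C2(O)CC[C@@H](C)[C@](C)(CCc3ccoc3)CC12
F7 | step 13 | methyl (5R,6R)-5-[2-(furan-3-yl)ethyl]-8a-hydroxy-3-(methanesulfonyloxy)-5,6-dimethyldecahydroazulene-1-carboxylate | CS(=O)(=O)OC1CC(C(=O)OC)C2(O)CC[C@@H](C)[C@](C)(CCc3ccoc3)CC12
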